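**Plan**

1. Retrosynthesis: the last C–C cut is C11–C7, which opens the lactone to the O6 acrylate of a 4-acyloxycyclohept-2-en-1-one. With C9 as a ketone, C7 is the β-carbon of an enone inside the seven-membered ring and O6 sits on the adjacent γ-carbon C6, so the acrylate α-carbon reaches C7 through a five-membered transition state.
2. Earlier cuts are C7=C8 (ring-closing metathesis), C1–C2 (acetylide to ketone) and C1–C10 (crotylboration). They lead to D-arabinose (C1, C5, C6, C7), a (Z)-crotylboronate (C8, C9, C10, C14), (R)-but-3-yn-2-ol (C2–C4, C15), acryloyl chloride (C11–C13) and (S)-2-methylbutanoic acid.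
3. Forward order: the acyclic chain is assembled, the seven-membered ring is closed by metathesis, and the lactone ring is closed by the key step. The C9 ketone is then reduced and the alkyne is hydrated to the C2 ketone.
4. Stereochemistry: C5 and C6 come from C2 and C3 of D-arabinose. C10 comes from the syn-selective, Felkin-face (Z)-crotylboration and C1 from Felkin–Anh acetylide addition. C7 follows from the cis ring fusion forced by the O6 tether and C9 from hydride delivery by the C1 hydroxyl. C4 and the ester stereocentre come from the chiral pool.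
5. The alkyne masks the C2 ketone until the C9 hydroxyl, which is cis to it on the ring, directs its regioselective hydration.

Key step: step 16

Remark: atoms are numbered as in a 4,5-seco-guaianolide (C1 tertiary carbinol, C2–C4 and C15 side chain, C5 ester-bearing carbon, C6 lactone carbinol, C7 ring fusion, C8 methylene, C9 carbinol, C10 with methyl C14, C11–C13 methylene lactone). Glycoside 2 is used as the anomeric mixture because its anomeric carbon becomes the aldehyde carbon in step 4.

**Route**

Step 1
Reactants: 1 D-arabinose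
Product: 2 methyl D-arabinofuranoside (anomeric mixture)
Conditions: AcCl (0.1 equiv), MeOH, rt; pyridine quench
Reagents that add atoms: methanol, CO
Why: Kinetically controlled Fischer glycosidation should trap the furanose form, and no stereocentre that survives is created.

Step 2
Reactants: 2 methyl D-arabinofuranoside
Product: 3 methyl 5-deoxy-5-iodo-D-arabinofuranoside
Conditions: PPh3, iodine, imidazole, THF, 0 °C to rt
Reagents that add atoms: iodine, [I][I]
Why: Garegg–Samuelsson (Appel-type) iodination should convert only the primary 5-hydroxyl, the two secondary hydroxyls being too hindered for the alkoxyphosphonium intermediate.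

Step 3
Reactants: 3 methyl 5-deoxy-5-iodo-D-arabinofuranoside
Product: 4 methyl 5-deoxy-5-iodo-2,3-bis-O-(triethylsilyl)-D-arabinofuranoside
Conditions: Et3SiOTf, 2,6-lutidine, CH2Cl2, −78 to 0 °C
Reagents that add atoms: triethylsilyl trifluoromethanesulfonate, CC[Si](CC)(CC)OS(=O)(=O)C(F)(F)F
Why: Silyl triflate with a hindered base silylates both secondary hydroxyls without displacing the primary iodide, and the non-chelating triethylsilyl ethers can later be removed beside a TBS ether.

Step 4
Reactants: 4 methyl 5-deoxy-5-iodo-2,3-bis-O-(triethylsilyl)-D-arabinofuranoside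
Product: 5 (2S,3R)-2,3-bis(triethylsilyloxy)pent-4-enal
Conditions: activated Zn dust, THF/H2O (4:1), sonication, 40 °C
Reagents that add atoms: none
Why: Bernet–Vasella reductive fragmentation: zinc inserts into the carbon–iodine bond, β-elimination expels the ring oxygen and the hemiacetal anion collapses to the aldehyde, leaving the two silyloxy stereocentres (future C5 and C6) untouched.

Step 5
Reactants: 5 (2S,3R)-2,3-bis(triethylsilyloxy)pent-4-enal; 6 (Z)-crotylboronic acid pinacol ester
Product: 8 (3S,4R,5R,6R)-3-methyl-5,6-bis(triethylsilyloxy)octa-1,7-dien-4-ol, via pinacol borate ester 7 (not isolated)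
Conditions: 6 (1.5 equiv), toluene, 4 Å molecular sieves, −78 °C to rt; then H2O, pH 7 buffer
Reagents that add atoms: none
Why: Hoffmann–Roush allylboration through a closed chair transition state: the (Z)-crotyl geometry gives the syn relation of the new carbinol and the C10 methyl, and the aldehyde should react on the Felkin (Cornforth) face anti to the α-silyloxy group, which together set C10 as in the target (the carbinol itself is oxidised in step 6).

Step 6
Reactants: 8 (3S,4R,5R,6R)-3-methyl-5,6-bis(triethylsilyloxy)octa-1,7-dien-4-ol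
Product: 9 (3S,5S,6R)-3-methyl-5,6-bis(triethylsilyloxy)octa-1,7-dien-4-one
Conditions: Dess–Martin periodinane, NaHCO3, CH2Cl2, 0 °C to rt
Reagents that add atoms: none
Why: Dess–Martin oxidation under buffered, non-basic conditions should give the β,γ-unsaturated ketone without epimerising C10 or moving the vinyl group into conjugation.

Step 7
Reactants: 10 (R)-but-3-yn-2-ol
Product: 11 (R)-3-(tert-butyldimethylsilyloxy)but-1-yne
Conditions: TBSCl, imidazole, CH2Cl2, rt
Reagents that add atoms: tert-butyldimethylsilyl chloride, CC(C)(C)[Si](C)(C)Cl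
Why: Standard silylation; the TBS ether protects O4 through the organometallic and acylation steps and does not touch the stereocentre.

Step 8
Reactants: 9 (3S,5S,6R)-3-methyl-5,6-bis(triethylsilyloxy)octa-1,7-dien-4-one; 11 (R)-3-(tert-butyldimethylsilyloxy)but-1-yne
Product: 13 (3S,4R,5S,6R)-4-[(3R)-3-(tert-butyldimethylsilyloxy)but-1-ynyl]-3-methyl-5,6-bis(triethylsilyloxy)octa-1,7-dien-4-ol, via lithium acetylide 12 (not isolated)
Conditions: 11, n-BuLi, THF, −78 °C; anhydrous CeCl3, −78 °C; then 9, −78 °C; aq. NH4Cl
Reagents that add atoms: none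
Why: 1,2-Addition of a weakly basic alkynylcerium reagent (the C10–H is not removed) under polar Felkin–Anh control: the nucleophile should attack anti to the non-chelating C5–OSiEt3 bond, setting C1 with its hydroxyl trans to O5 on the later ring.

Step 9
Reactants: 13 tertiary propargylic alcohol
Product: 14 terminal epoxide of 13 at the C10 vinyl group (oxirane on C9, both C9 epimers)
Conditions: VO(acac)2 (5 mol %), t-BuOOH (in decane), CH2Cl2, rt
Reagents that add atoms: tert-butyl hydroperoxide, CC(C)(C)OO
Why: Hydroxyl-directed vanadium-catalysed epoxidation: the tertiary C1 alkoxide binds vanadium and should deliver oxygen only to the homoallylic alkene on C10, leaving the more remote, silyloxy-deactivated C7 vinyl group and the alkyne intact; both C9 epimers serve because C9 later becomes a ketone.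

Step 10
Reactants: 14 terminal epoxide
Product: 15 5-[(3R)-3-(tert-butyldimethylsilyloxy)but-1-ynyl]-4-methyl-6,7-bis(triethylsilyloxy)nona-1,8-diene-3,5-diol (C9 carbinol epimers; C1, C5, C6, C10 as in 13)
Conditions: Me3S+ I− (8 equiv), n-BuLi (7.5 equiv), THF, −10 °C to rt
Reagents that add atoms: trimethylsulfonium iodide, C[S+](C)C.[I-]
Why: Dimethylsulfonium methylide opens the terminal epoxide at its CH2 carbon and the resulting sulfonium alkoxide eliminates dimethyl sulfide, a known one-carbon homologation of terminal epoxides to allylic alcohols that gives the vinyl carbinol needed for ring closure.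

Step 11
Reactants: 15 diene diol
Product: 16 6-[(3R)-3-(tert-butyldimethylsilyloxy)but-1-ynyl]-7-methyl-4,5-bis(triethylsilyloxy)cyclohept-2-ene-1,6-diol (C9 epimers)
Conditions: (H2IMes)(PCy3)Cl2Ru=CHPh (second-generation Grubbs catalyst, 10 mol %), CH2Cl2 (0.005 M), 40 °C
Reagents that add atoms: none
Why: Ring-closing metathesis of the two terminal vinyl groups forms the C7=C8 bond of the seven-membered ring with loss of ethylene; the internal alkyne lies between a fully substituted carbon and a silyloxy-bearing carbon and should be too hindered to engage the ruthenium carbene.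

Step 12
Reactants: 16 cycloheptene diol
Product: 17 (4R,5S,6R,7R)-6-[(3R)-3-(tert-butyldimethylsilyloxy)but-1-ynyl]-6-hydroxy-7-methyl-4,5-bis(triethylsilyloxy)cyclohept-2-en-1-one
Conditions: Dess–Martin periodinane, NaHCO3, CH2Cl2, 0 °C to rt
Reagents that add atoms: none
Why: Dess–Martin oxidation of the only secondary (allylic) hydroxyl gives the ring enone and merges the C9 epimers; the tertiary C1 hydroxyl cannot be oxidised.

Step 13
Reactants: 17 cycloheptenone bis(triethylsilyl) ether
Product: 18 (4R,5S,6R,7R)-6-[(3R)-3-(tert-butyldimethylsilyloxy)but-1-ynyl]-4,5,6-trihydroxy-7-methylcyclohept-2-en-1-one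
Conditions: HF·pyridine, pyridine, THF, 0 °C
Reagents that add atoms: none
Why: Buffered HF·pyridine should cleave the two triethylsilyl ethers much faster than the secondary TBS ether, freeing O5 and O6 only.

Step 14
Reactants: 18 triol; 19 acryloyl chloride
Product: 20 4-O-acryloyl derivative of 18 (acrylate on C6 in skeleton numbering)
Conditions: 19 (1.1 equiv), i-Pr2NEt, CH2Cl2, −78 °C
Reagents that add atoms: none
Why: Kinetically selective acylation: the allylic C6 hydroxyl should react first, the C5 hydroxyl next to the quaternary C1 and the tertiary C1 hydroxyl being much more hindered at low temperature.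

Step 15
Reactants: 20 C6 acrylate; 21 (S)-2-methylbutanoic acid
Product: 22 4-O-acryloyl-5-O-[(S)-2-methylbutanoyl] derivative of 18
Conditions: 21 (1.5 equiv), DCC, DMAP (0.2 equiv), CH2Cl2, 0 °C to rt
Reagents that add atoms: none
Why: Steglich esterification acylates the remaining secondary C5 hydroxyl, the tertiary hydroxyl is inert, and carbodiimide activation should not epimerise the α-stereocentre of the acid.

Step 16
Reactants: 22 acrylate of the γ-hydroxy ring enone
Product: 23 cis-fused α-methylene-γ-butyrolactone with C9 ketone (C1 hydroxyl free, C2≡C3 alkyne, O4 as TBS ether, O5 as (S)-2-methylbutanoate)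
Conditions: PBu3 (0.3 equiv), t-AmOH, rt
Reagents that add atoms: none
Why: Intramolecular Rauhut–Currier reaction: PBu3 adds to the unsubstituted acrylate terminus C13, the phosphonium enolate attacks the enone β-carbon C7 through C11, and solvent-mediated proton transfer from C11 to C8 followed by E1cB loss of PBu3 restores the C11=C13 methylene. The closest known reaction is the phosphine-catalysed cyclisation of acrylates of 4-hydroxycyclohexa-2,5-dienones to cis-fused α-methylene-γ-butyrolactones. The lactone ring (O6–C12–C11–C7–C6) closes in the 5-exo-trig mode. The new stereocentre C7 is controlled by the tether, because the three-atom O–C(=O)–C unit anchored on C6 can reach C7 only on the face that carries O6, which gives the cis ring fusion of the target. The step needs the phosphine to add to the acrylate and not to the ring enone, which the unhindered CH2 terminus of the acrylate against the β-substituted C7 should secure, and it must leave C10 next to the C9 ketone unepimerised, which the neutral, weakly basic conditions and protonation of the ring enolate at the non-stereogenic C8 should secure.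

Step 17
Reactants: 23 lactone ketone
Product: 24 C9 alcohol (C9–OH trans to C1–OH and cis to the alkynyl group; other centres as in 23)
Conditions: Me4NBH(OAc)3 (5 equiv), AcOH/MeCN (1:1), −25 °C
Reagents that add atoms: none
Why: Evans–Saksena reduction: the C1 hydroxyl exchanges onto boron and delivers hydride to the C9 ketone on its own face, which should give the 1,3-anti (trans) diol and thus C9 as in the target, while the lactone, esters, alkyne and methylene lactone are not reduced by this mild reagent.

Step 18
Reactants: 24 C9 alcohol with C2≡C3 alkyne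
Product: 26 4-O-tert-butyldimethylsilyl ether of the target, via bridged enol ether 25 (not isolated)
Conditions: (JohnPhos)Au(MeCN)SbF6 (5 mol %), THF/H2O (10:1), rt
Reagents that add atoms: water, O
Why: Gold-catalysed alkynol cycloisomerisation and hydrolysis: the C9 hydroxyl, cis to the alkynyl group across C10, should add 5-exo-dig to C2 of the gold-activated alkyne, and water then hydrolyses the exocyclic enol ether, which places the carbonyl on C2 and not on C3.

Step 19
Reactants: 26 TBS ether of the target
Product: 27 target compound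
Conditions: HF·pyridine, pyridine, THF, 0 °C to rt
Reagents that add atoms: none
Why: Buffered fluoride cleavage of the last silyl ether under mildly acidic conditions that the β-hydroxy ketone, the two esters and the methylene lactone should tolerate, with no stereocentre affected.

**Compound list**

1 | D-arabinose | O=C[C@@H](O)[C@H](O)[C@H](O)CO | starting material
2 | methyl D-arabinofuranoside (anomeric mixture) | COC1[C@@H](O)[C@H](O)[C@@H](CO)O1 | intermediate
3 | methyl 5-deoxy-5-iodo-D-arabinofuranoside | COC1[C@@H](O)[C@H](O)[C@@H](CI)O1 | intermediate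
4 | methyl 5-deoxy-5-iodo-2,3-bis-O-(triethylsilyl)-D-arabinofuranoside | COC1[C@@H](O[Si](CC)(CC)CC)[C@H](O[Si](CC)(CC)CC)[C@@H](CI)O1 | intermediate
5 | (2S,3R)-2,3-bis(triethylsilyloxy)pent-4-enal | O=C[C@@H](O[Si](CC)(CC)CC)[C@H](O[Si](CC)(CC)CC)C=C | intermediate
6 | (Z)-crotylboronic acid pinacol ester | C/C=C\CB1OC(C)(C)C(C)(C)O1 | starting material
7 | pinacol borate ester of 8 (not isolated) | C=C[C@@H](O[Si](CC)(CC)CC)[C@H](O[Si](CC)(CC)CC)[C@H](OB1OC(C)(C)C(C)(C)O1)[C@@H](C)C=C | intermediate
8 | (3S,4R,5R,6R)-3-methyl-5,6-bis(triethylsilyloxy)octa-1,7-dien-4-ol | C=C[C@@H](O[Si](CC)(CC)CC)[C@H](O[Si](CC)(CC)CC)[C@H](O)[C@@H](C)C=C | intermediate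
9 | (3S,5S,6R)-3-methyl-5,6-bis(triethylsilyloxy)octa-1,7-dien-4-one | C=C[C@@H](O[Si](CC)(CC)CC)[C@H](O[Si](CC)(CC)CC)C(=O)[C@@H](C)C=C | intermediate
10 | (R)-but-3-yn-2-ol | C#C[C@@H](C)O | starting material
11 | (R)-3-(tert-butyldimethylsilyloxy)but-1-yne | C#C[C@@H](C)O[Si](C)(C)C(C)(C)C | intermediate
12 | lithium acetylide of 11 (not isolated) | [Li]C#C[C@@H](C)O[Si](C)(C)C(C)(C)C | intermediate
13 | (3S,4R,5S,6R)-4-[(3R)-3-(tert-butyldimethylsilyloxy)but-1-ynyl]-3-methyl-5,6-bis(triethylsilyloxy)octa-1,7-dien-4-ol | C=C[C@@H](O[Si](CC)(CC)CC)[C@H](O[Si](CC)(CC)CC)[C@](O)(C#C[C@@H](C)O[Si](C)(C)C(C)(C)C)[C@@H](C)C=C | intermediate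
14 | terminal epoxide of 13 at the C10 vinyl group (C9 epimers) | C=C[C@@H](O[Si](CC)(CC)CC)[C@H](O[Si](CC)(CC)CC)[C@](O)(C#C[C@@H](C)O[Si](C)(C)C(C)(C)C)[C@@H](C)C1CO1 | intermediate
15 | 5-[(3R)-3-(tert-butyldimethylsilyloxy)but-1-ynyl]-4-methyl-6,7-bis(triethylsilyloxy)nona-1,8-diene-3,5-diol (C9 epimers) | C=C[C@@H](O[Si](CC)(CC)CC)[C@H](O[Si](CC)(CC)CC)[C@](O)(C#C[C@@H](C)O[Si](C)(C)C(C)(C)C)[C@@H](C)C(O)C=C | intermediate
16 | 6-[(3R)-3-(tert-butyldimethylsilyloxy)but-1-ynyl]-7-methyl-4,5-bis(triethylsilyloxy)cyclohept-2-ene-1,6-diol (C9 epimers) | CC[Si](CC)(CC)O[C@@H]1C=CC(O)[C@H](C)[C@@](O)(C#C[C@@H](C)O[Si](C)(C)C(C)(C)C)[C@H]1O[Si](CC)(CC)CC | intermediate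
17 | (4R,5S,6R,7R)-6-[(3R)-3-(tert-butyldimethylsilyloxy)but-1-ynyl]-6-hydroxy-7-methyl-4,5-bis(triethylsilyloxy)cyclohept-2-en-1-one | CC[Si](CC)(CC)O[C@@H]1C=CC(=O)[C@H](C)[C@@](O)(C#C[C@@H](C)O[Si](C)(C)C(C)(C)C)[C@H]1O[Si](CC)(CC)CC | intermediate
18 | (4R,5S,6R,7R)-6-[(3R)-3-(tert-butyldimethylsilyloxy)but-1-ynyl]-4,5,6-trihydroxy-7-methylcyclohept-2-en-1-one | O[C@@H]1C=CC(=O)[C@H](C)[C@@](O)(C#C[C@@H](C)O[Si](C)(C)C(C)(C)C)[C@H]1O | intermediate
19 | acryloyl chloride | C=CC(=O)Cl | starting material
20 | 4-O-acryloyl derivative of 18 | C=CC(=O)O[C@@H]1C=CC(=O)[C@H](C)[C@@](O)(C#C[C@@H](C)O[Si](C)(C)C(C)(C)C)[C@H]1O | intermediate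
21 | (S)-2-methylbutanoic acid | CC[C@H](C)C(=O)O | starting material
22 | 4-O-acryloyl-5-O-[(S)-2-methylbutanoyl] derivative of 18 | C=CC(=O)O[C@@H]1C=CC(=O)[C@H](C)[C@@](O)(C#C[C@@H](C)O[Si](C)(C)C(C)(C)C)[C@H]1OC(=O)[C@@H](C)CC | intermediate
23 | cis-fused α-methylene-γ-butyrolactone 9-ketone with alkyne side chain | C=C1C(=O)O[C@@H]2[C@H]1CC(=O)[C@H](C)[C@@](O)(C#C[C@@H](C)O[Si](C)(C)C(C)(C)C)[C@H]2OC(=O)[C@@H](C)CC | intermediate
24 | 9-hydroxy lactone with alkyne side chain | C=C1C(=O)O[C@@H]2[C@H]1C[C@@H](O)[C@H](C)[C@@](O)(C#C[C@@H](C)O[Si](C)(C)C(C)(C)C)[C@H]2OC(=O)[C@@H](C)CC | intermediate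
25 | bridged (Z)-enol ether from O9 to C2 (not isolated) | C=C1C(=O)O[C@@H]2[C@H]1C[C@H]3O/C(=C\[C@@H](C)O[Si](C)(C)C(C)(C)C)[C@](O)([C@H]3C)[C@H]2OC(=O)[C@@H](C)CC | intermediate
26 | 4-O-tert-butyldimethylsilyl ether of the target | C=C1C(=O)O[C@@H]2[C@H]1C[C@@H](O)[C@H](C)[C@@](O)(C(=O)C[C@@H](C)O[Si](C)(C)C(C)(C)C)[C@H]2OC(=O)[C@@H](C)CC | intermediate
27 | target compound CNP0291806.4 | C=C1C(=O)O[C@@H]2[C@H]1C[C@@H](O)[C@H](C)[C@@](O)(C(=O)C[C@@H](C)O)[C@H]2OC(=O)[C@@H](C)CC | target

Total step count: 19. Longest linear sequence: 18 steps (steps 1–6 and 8–19); step 7 prepares the alkyne fragment.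

**Steps most likely to fail**

Step 18. The hydration may lose its regiocontrol: 6-endo attack would place the carbonyl on C3, and ionisation of the tertiary propargylic alcohol could lead to Meyer–Schuster rearrangement. The fallback sets out from 24 and comes back at 26, and replaces π-activation by a silicon tether. Selective silylation of the secondary C9 hydroxyl with 1,1,3,3-tetramethyldisilazane should give the hydrodimethylsilyl ether F1. Intramolecular syn-hydrosilylation with H2PtCl6 (6-exo-dig) should place silicon on C2 and give the cyclic alkenylsiloxane F2. Tamao–Fleming oxidation (H2O2, KF, KHCO3, THF/MeOH, 0 °C) then converts the C2–Si bond into the C2 ketone and frees the C9 hydroxyl, giving 26.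

Step 11. The ruthenium carbene may engage the internal alkyne (ring-closing enyne metathesis to a five-membered ring) and not the second alkene. The fallback sets out from 15 and comes back at 16, and masks the alkyne. Co2(CO)8 in CH2Cl2 should give the hexacarbonyldicobalt alkyne complex F3. Ring-closing metathesis with the same ruthenium catalyst gives the complexed cycloheptene F4. Oxidative decomplexation with trimethylamine N-oxide returns 16.

Step 16. The phosphine may add to the ring enone, the acrylate may oligomerise, or C10 may epimerise before cyclisation. The fallback sets out from 18 and comes back at 23, and forms the same C7–C11 bond with a stabilised carbanion. The C6 hydroxyl is acylated with diethylphosphonoacetic acid and DCC to give the phosphonoacetate F5. Steglich esterification of the C5 hydroxyl with 21 gives the diester F6. Intramolecular Michael addition of the phosphonoacetate carbanion to C7 (Cs2CO3, MeCN, 0 °C) should give the cis-fused phosphono lactone F7 as a mixture at C11. Horner–Wadsworth–Emmons methylenation with aqueous formaldehyde and K2CO3 then gives 23.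

**Further compounds**

F1 | step 18 | 9-O-(dimethylsilyl) ether of 24 | C=C1C(=O)O[C@@H]2[C@H]1C[C@@H](O[SiH](C)C)[C@H](C)[C@@](O)(C#C[C@@H](C)O[Si](C)(C)C(C)(C)C)[C@H]2OC(=O)[C@@H](C)CC
F2 | step 18 | cyclic alkenylsiloxane with silicon on C2 (from O9) | C=C1C(=O)O[C@@H]2[C@H]1C[C@H]3O[Si](C)(C)/C(=C/[C@@H](C)O[Si](C)(C)C(C)(C)C)[C@](O)([C@H]3C)[C@H]2OC(=O)[C@@H](C)CC
F3 | step 11 | hexacarbonyldicobalt complex of the alkyne of 15 | C=C[C@@H](O[Si](CC)(CC)CC)[C@H](O[Si](CC)(CC)CC)[C@](O)(C45C6([C@@H](C)O[Si](C)(C)C(C)(C)C)[Co]4(=C=O)(=C=O)(=C=O)[Co]56(=C=O)(=C=O)=C=O)[C@@H](C)C(O)C=C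
F4 | step 11 | hexacarbonyldicobalt complex of the alkyne of 16 | CC[Si](CC)(CC)O[C@@H]1C=CC(O)[C@H](C)[C@@](O)(C45C6([C@@H](C)O[Si](C)(C)C(C)(C)C)[Co]4(=C=O)(=C=O)(=C=O)[Co]56(=C=O)(=C=O)=C=O)[C@H]1O[Si](CC)(CC)CC
F5 | step 16 | 4-O-(diethylphosphonoacetyl) derivative of 18 | CCOP(=O)(OCC)CC(=O)O[C@@H]1C=CC(=O)[C@H](C)[C@@](O)(C#C[C@@H](C)O[Si](C)(C)C(C)(C)C)[C@H]1O
F6 | step 16 | 4-O-(diethylphosphonoacetyl)-5-O-[(S)-2-methylbutanoyl] derivative of 18 | CCOP(=O)(OCC)CC(=O)O[C@@H]1C=CC(=O)[C@H](C)[C@@](O)(C#C[C@@H](C)O[Si](C)(C)C(C)(C)C)[C@H]1OC(=O)[C@@H](C)CC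
F7 | step 16 | cis-fused α-(diethylphosphono)-γ-butyrolactone 9-ketone (C11 epimers) | CCOP(=O)(OCC)C1C(=O)O[C@@H]2[C@H]1CC(=O)[C@H](C)[C@@](O)(C#C[C@@H](C)O[Si](C)(C)C(C)(C)C)[C@H]2OC(=O)[C@@H](C)CC
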